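Numbering and reading of the SMILES: diterpene chain from C1 (CH2OH of the 3-methylbut-2-enol arm) to C16 (CH2OH of the 2-methylbut-2-enol arm). O11 is the ring ether oxygen on C11 and O7 the lactone oxygen on C7. The SMILES reads as 6S,7R,10S,11R,2Z,14Z. The core is a 6,8-dioxabicyclo[3.2.2]nonan-7-one, in which oxepane, 1,4-dioxan-2-one and ε-lactone rings share the bridgeheads C7 and C11.
Cuts, in retrosynthetic order: three silyl ethers; C3–C4 (B-alkyl Suzuki); O11–C6 together with O7–C(=O) (one flask); C11–C12 (Grignard addition to an α-keto ester); C10–C11 (diazoacetate aldol); C4–C5 (Wittig).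
Enabling feature: C6 lies between the fully substituted carbinol carbon C7 and the C5–C4 ethylene of the neryl arm. With C4=C5 as a vinyl group, the O–C6–C7–O edge of the dioxanone ring is a vinyl epoxide. The other edge, O11–C11–C(=O), is an α-hydroxy ester held close by the C8–C10 bridge.
Forward: nerol gives the C4–C10 vinyl epoxide aldehyde, ethyl diazoacetate brings C11 and the carboxyl carbon, and a Grignard reagent brings C12–C16. Zerovalent palladium then folds the open chain into the oxepane and lactone rings in one flask. The vinyl group left on C6 carries in C1–C3.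
Stereochemistry: C6 and C7 come from Sharpless epoxidation of nerol (C6 is copied by double inversion in the key step). C10 comes from the Bu2Mg/ProPhenol aldol, and C11 from Felkin–Anh addition next to C10. Both Z olefins come from chelate-directed carbo- or hydrometallation of propargylic alcohols.

Key step: step 13

Remark: the enantiomer of the ligand in step 5 is chosen so that (10S)-8 is formed; both ligand antipodes are commercial.

Step 1
Reactants: 1 nerol
Product: 2 (2S,3R)-2,3-epoxynerol
Conditions: Ti(Oi-Pr)4 (10 mol %), L-(+)-diethyl tartrate (12 mol %), t-BuOOH, 4 Å MS, CH2Cl2, −20 °C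
Reagents that add atoms: tert-butyl hydroperoxide CC(C)(C)OO
Why: Katsuki–Sharpless asymmetric epoxidation touches only the allylic-alcohol olefin, the L-(+)-tartrate delivers oxygen to the face that gives 6S,7R, and the Z geometry of nerol fixes C5 and C8 cis on the oxirane.

Step 2
Reactants: 2 (2S,3R)-2,3-epoxynerol
Product: 3 (2R,3R)-epoxy aldehyde
Conditions: TEMPO (10 mol %), PhI(OAc)2, CH2Cl2, rt
Reagents that add atoms: none
Why: The oxoammonium (TEMPO) oxidation stops at the aldehyde and leaves the epoxide, the trisubstituted olefin and both stereocentres untouched.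

Step 3
Reactants: 3 (2R,3R)-epoxy aldehyde
Product: 4 (2R,3S)-vinyl epoxide with prenyl tail
Conditions: MePPh3Br, NaN(SiMe3)2, THF, −78 °C → 0 °C
Reagents that add atoms: methyltriphenylphosphonium bromide C[P+](c1ccccc1)(c1ccccc1)c1ccccc1.[Br-]
Why: Wittig methylenation of an α,β-epoxy aldehyde at low temperature is the standard entry to vinyl epoxides and does not epimerise C6.

Step 4
Reactants: 4 (2R,3S)-vinyl epoxide with prenyl tail
Product: 6 3-[(2R,3S)-3-ethenyl-2-methyloxiran-2-yl]propanal, via secondary ozonide 5 (not isolated)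
Conditions: O3 (1 equiv, Sudan Red 7B end-point), CH2Cl2, −78 °C; then Me2S, −78 °C → rt
Reagents that add atoms: ozone [O-][O+]=O
Why: Ozonolysis to a dye end-point cleaves the electron-rich trisubstituted olefin much faster than the monosubstituted vinyl group, which the adjacent epoxide oxygen deactivates.

Step 5
Reactants: 6 3-[(2R,3S)-3-ethenyl-2-methyloxiran-2-yl]propanal; 7 ethyl diazoacetate
Product: 8 (10S)-β-hydroxy-α-diazo ester
Conditions: ProPhenol (5 mol %, antipode giving the 10S alcohol), Bu2Mg (10 mol %), cis-cyclopentane-1,2-diol (5 mol %), THF, −20 °C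
Reagents that add atoms: none
Why: The catalytic asymmetric direct aldol addition of ethyl diazoacetate sets C10 under catalyst control because the existing centres are too remote to matter, and Re-face attack is needed to give 10S.

Step 6
Reactants: 8 (10S)-β-hydroxy-α-diazo ester
Product: 9 (10S)-β-silyloxy-α-diazo ester
Conditions: TBSCl, imidazole, DMF, rt
Reagents that add atoms: tert-butyldimethylsilyl chloride CC(C)(C)[Si](C)(C)Cl
Why: Standard silylation of the secondary alcohol installs the bulky non-chelating group that step 12 needs for Felkin–Anh control and that keeps O10 out of the key step.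

Step 7
Reactants: 9 (10S)-β-silyloxy-α-diazo ester
Product: 10 (10S)-β-silyloxy-α-keto ester
Conditions: dimethyldioxirane (acetone solution, 1.1 equiv), CH2Cl2, 0 °C; 4 Å MS
Reagents that add atoms: dimethyldioxirane CC1(C)OO1
Why: Oxygen-atom transfer from the dioxirane to the nucleophilic diazo carbon with loss of N2 is the known conversion of α-diazo esters into α-keto esters and should outrun epoxidation of the electron-poor vinyl group.

Step 8
Reactants: 11 propargyl alcohol
Product: 13 (2Z)-3-iodo-2-methylprop-2-en-1-ol, via alkenylmagnesium alkoxide 12 (not isolated)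
Conditions: MeMgBr (2.5 equiv), CuI (10 mol %), THF, −10 °C → rt; then I2, −10 °C
Reagents that add atoms: methylmagnesium bromide C[Mg]Br; iodine II
Why: Copper-catalysed anti-carbomagnesiation of the propargylic alkoxide gives a chelated alkenylmagnesium species, and iodinolysis with retention places iodine cis to CH2OH.

Step 9
Reactants: 13 (2Z)-3-iodo-2-methylprop-2-en-1-ol
Product: 14 TBS ether of the (Z)-iodo alcohol
Conditions: TBSCl, imidazole, CH2Cl2, rt
Reagents that add atoms: tert-butyldimethylsilyl chloride CC(C)(C)[Si](C)(C)Cl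
Why: Standard silylation of a primary allylic alcohol leaves the olefin geometry unchanged.

Step 10
Reactants: 14 TBS ether of the (Z)-iodo alcohol; 15 ethylene oxide
Product: 17 (3Z)-5-(TBS-oxy)-4-methylpent-3-en-1-ol, via vinyllithium 16 (not isolated)
Conditions: t-BuLi (2 equiv), Et2O, −78 °C; then ethylene oxide, BF3·OEt2, −78 °C
Reagents that add atoms: none
Why: Iodine–lithium exchange with retention of geometry followed by Lewis-acid-promoted epoxide opening adds C12–C13, and the low temperature in ether should forestall O-to-C silyl migration.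

Step 11
Reactants: 17 (3Z)-5-(TBS-oxy)-4-methylpent-3-en-1-ol
Product: 18 (Z)-homoallylic bromide
Conditions: CBr4, PPh3, 2,6-lutidine, CH2Cl2, 0 °C
Reagents that add atoms: carbon tetrabromide BrC(Br)(Br)Br
Why: The Appel reaction converts the primary alcohol into the bromide under near-neutral conditions that spare the allylic silyl ether and the Z olefin.

Step 12
Reactants: 18 (Z)-homoallylic bromide; 10 (10S)-β-silyloxy-α-keto ester
Product: 20 (6S,7R,10S,11R)-vinyl epoxide α-hydroxy ester, via homoallyl Grignard reagent 19 (not isolated)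
Conditions: Mg, THF, rt; then 10, THF, −78 °C
Reagents that add atoms: none
Why: Grignard addition takes the more electrophilic ketone carbonyl of the α-keto ester, magnesium holds the two carbonyl groups s-cis, and the nucleophile enters anti to the non-chelating C10–OSi bond (polar Felkin–Anh model), which sets 11R.

Step 13
Reactants: 20 (6S,7R,10S,11R)-vinyl epoxide α-hydroxy ester
Product: 23 (1R,2S,5R,9S)-9-ethenyl-6,8-dioxabicyclo[3.2.2]nonan-7-one bis-TBS ether, via allylpalladium alkoxide 21 (not isolated), via oxepane hydroxy ester 22 (not isolated)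
Conditions: Pd2(dba)3·CHCl3 (2.5 mol %), P(Oi-Pr)3 (20 mol %), 5 Å MS, THF, rt; then KOt-Bu (10 mol %), same flask, rt → 40 °C
Reagents that add atoms: none
Why: Zerovalent palladium ionises the allylic C6–O bond of the vinyl epoxide with inversion to the allylpalladium alkoxide 21, the C7 alkoxide takes the proton of the more acidic α-hydroxy ester, O11 attacks C6 on the face away from the metal to give oxepane 22, and the C7 alkoxide (kept alive by the catalytic KOt-Bu) then expels ethoxide from the C11 ester; should acyl transfer come first, the same two bonds form in the reverse order and lead to the same product. The closest known reaction type is the Tsuji–Trost cyclisation of hydroxy vinyl epoxides to 2-vinyl-3-hydroxy cyclic ethers with net retention, followed by ordinary alkoxide-catalysed lactonisation. The oxepane closes in the 7-exo mode at the substituted allyl terminus (the vinyl group stays outside the ring), helped by the two fully substituted carbons C7 and C11 in the tether, and the lactone closes by 6-exo-trig addition–elimination, which completes the 1,4-dioxan-2-one and ε-lactone rings of the bicycle in one event. C6 is the only centre that is broken and re-made, and the double inversion copies the 6S configuration written by the Sharpless epoxidation, while 7R and 11R place O7 and the ester on the same face of the oxepane so that bridging is possible. The step needs C6 over C4 (seven- against nine-membered ring), O11 over O10 (silylated) and over O7 (its return only re-forms the epoxide, and the fully substituted C7 offers no hydrogen for diene or ketone formation), and ring closure faster than face exchange of the allyl complex through its C4-bound σ form, which low catalyst loading, a halide-free medium and the phosphite ligand should secure.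

Step 14
Reactants: 24 but-2-yn-1-ol
Product: 26 (2Z)-3-iodobut-2-en-1-ol, via cyclic alkenylaluminate 25 (not isolated)
Conditions: NaAlH2(OCH2CH2OMe)2, THF, 0 °C → rt; then I2, −78 °C
Reagents that add atoms: iodine II
Why: Alkoxide-directed trans-hydroalumination puts aluminium on C3 inside a five-membered chelate, and iodinolysis with retention gives the Z iodide.

Step 15
Reactants: 26 (2Z)-3-iodobut-2-en-1-ol
Product: 27 TBS ether of (2Z)-3-iodobut-2-en-1-ol
Conditions: TBSCl, imidazole, CH2Cl2, rt
Reagents that add atoms: tert-butyldimethylsilyl chloride CC(C)(C)[Si](C)(C)Cl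
Why: Standard silylation of a primary allylic alcohol leaves the olefin geometry unchanged.

Step 16
Reactants: 23 (1R,2S,5R,9S)-9-ethenyl-6,8-dioxabicyclo[3.2.2]nonan-7-one bis-TBS ether; 27 TBS ether of (2Z)-3-iodobut-2-en-1-ol
Product: 29 tris-TBS ether of the target, via B-alkyl-9-BBN adduct 28 (not isolated)
Conditions: 9-BBN (1.5 equiv), THF, rt; then 27, Pd(dppf)Cl2·CH2Cl2 (5 mol %), AsPh3, Cs2CO3, DMF–H2O, rt
Reagents that add atoms: none
Why: 9-BBN hydroborates only the monosubstituted vinyl group at its terminus, and the B-alkyl Suzuki–Miyaura coupling joins C4 to C3 with retention of the Z geometry under conditions that should spare the hindered lactone.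

Step 17
Reactants: 29 tris-TBS ether of the target
Product: 30 CNP0105745.1
Conditions: HF·pyridine, pyridine, THF, 0 °C → rt
Reagents that add atoms: none
Why: Buffered fluoride desilylation removes all three silyl ethers without base, so the lactone, the Z allylic alcohols and all stereocentres should stay intact.

Compound list
1 | nerol, (2Z)-3,7-dimethylocta-2,6-dien-1-ol | CC(C)=CCC/C(C)=C\CO | starting material
2 | [(2S,3R)-3-methyl-3-(4-methylpent-3-en-1-yl)oxiran-2-yl]methanol | OC[C@@H]1O[C@]1(C)CCC=C(C)C | intermediate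
3 | (2R,3R)-3-methyl-3-(4-methylpent-3-en-1-yl)oxirane-2-carbaldehyde | O=C[C@@H]1O[C@]1(C)CCC=C(C)C | intermediate
4 | (2R,3S)-3-ethenyl-2-methyl-2-(4-methylpent-3-en-1-yl)oxirane | C=C[C@@H]1O[C@]1(C)CCC=C(C)C | intermediate
5 | 3-{2-[(2R,3S)-3-ethenyl-2-methyloxiran-2-yl]ethyl}-5,5-dimethyl-1,2,4-trioxolane (epimers at the trioxolane carbon) | C=C[C@@H]1O[C@]1(C)CCC1OOC(C)(C)O1 | intermediate
6 | 3-[(2R,3S)-3-ethenyl-2-methyloxiran-2-yl]propanal | C=C[C@@H]1O[C@]1(C)CCC=O | intermediate
7 | ethyl diazoacetate | CCOC(=O)C=[N+]=[N-] | starting material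
8 | ethyl (3S)-2-diazo-5-[(2R,3S)-3-ethenyl-2-methyloxiran-2-yl]-3-hydroxypentanoate | C=C[C@@H]1O[C@]1(C)CC[C@H](O)C(=[N+]=[N-])C(=O)OCC | intermediate
9 | ethyl (3S)-3-[(tert-butyldimethylsilyl)oxy]-2-diazo-5-[(2R,3S)-3-ethenyl-2-methyloxiran-2-yl]pentanoate | C=C[C@@H]1O[C@]1(C)CC[C@H](O[Si](C)(C)C(C)(C)C)C(=[N+]=[N-])C(=O)OCC | intermediate
10 | ethyl (3S)-3-[(tert-butyldimethylsilyl)oxy]-5-[(2R,3S)-3-ethenyl-2-methyloxiran-2-yl]-2-oxopentanoate | C=C[C@@H]1O[C@]1(C)CC[C@H](O[Si](C)(C)C(C)(C)C)C(=O)C(=O)OCC | intermediate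
11 | propargyl alcohol | C#CCO | starting material
12 | bromomagnesium (2Z)-3-(bromomagnesio)-2-methylprop-2-en-1-olate | Br[Mg]OC/C(C)=C\[Mg]Br | intermediate
13 | (2Z)-3-iodo-2-methylprop-2-en-1-ol | OC/C(C)=C\I | intermediate
14 | tert-butyl{[(2Z)-3-iodo-2-methylprop-2-en-1-yl]oxy}dimethylsilane | CC(C)(C)[Si](C)(C)OC/C(C)=C\I | intermediate
15 | ethylene oxide | C1CO1 | starting material
16 | (1Z)-3-[(tert-butyldimethylsilyl)oxy]-2-methylprop-1-en-1-yllithium | CC(C)(C)[Si](C)(C)OC/C(C)=C\[Li] | intermediate
17 | (3Z)-5-[(tert-butyldimethylsilyl)oxy]-4-methylpent-3-en-1-ol | OCC/C=C(/C)CO[Si](C)(C)C(C)(C)C | intermediate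
18 | {[(2Z)-5-bromo-2-methylpent-2-en-1-yl]oxy}(tert-butyl)dimethylsilane | BrCC/C=C(/C)CO[Si](C)(C)C(C)(C)C | intermediate
19 | (3Z)-5-[(tert-butyldimethylsilyl)oxy]-4-methylpent-3-en-1-ylmagnesium bromide | Br[Mg]CC/C=C(/C)CO[Si](C)(C)C(C)(C)C | intermediate
20 | ethyl (2R,5Z)-7-[(tert-butyldimethylsilyl)oxy]-2-{(1S)-1-[(tert-butyldimethylsilyl)oxy]-3-[(2R,3S)-3-ethenyl-2-methyloxiran-2-yl]propyl}-2-hydroxy-6-methylhept-5-enoate | C=C[C@@H]1O[C@]1(C)CC[C@H](O[Si](C)(C)C(C)(C)C)[C@](O)(CC/C=C(/C)CO[Si](C)(C)C(C)(C)C)C(=O)OCC | intermediate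
21 | allylpalladium C7-alkoxide zwitterion from 20, drawn in its C6-bound σ form, phosphite ligands omitted | C=C[C@@H]([Pd+])[C@](C)([O-])CC[C@H](O[Si](C)(C)C(C)(C)C)[C@](O)(CC/C=C(/C)CO[Si](C)(C)C(C)(C)C)C(=O)OCC | intermediate
22 | ethyl (2R,3S,6R,7S)-3-[(tert-butyldimethylsilyl)oxy]-2-{(3Z)-5-[(tert-butyldimethylsilyl)oxy]-4-methylpent-3-en-1-yl}-7-ethenyl-6-hydroxy-6-methyloxepane-2-carboxylate | C/C(=C/CC[C@@]1(C(=O)OCC)O[C@@H](C=C)[C@](C)(O)CC[C@@H]1O[Si](C)(C)C(C)(C)C)CO[Si](C)(C)C(C)(C)C | intermediate
23 | (1R,2S,5R,9S)-2-[(tert-butyldimethylsilyl)oxy]-1-{(3Z)-5-[(tert-butyldimethylsilyl)oxy]-4-methylpent-3-en-1-yl}-9-ethenyl-5-methyl-6,8-dioxabicyclo[3.2.2]nonan-7-one | C/C(=C/CC[C@@]12O[C@@H](C=C)[C@@](C)(CC[C@@H]1O[Si](C)(C)C(C)(C)C)OC2=O)CO[Si](C)(C)C(C)(C)C | intermediate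
24 | but-2-yn-1-ol | CC#CCO | starting material
25 | sodium 2,2-bis(2-methoxyethoxy)-3-methyl-2,5-dihydro-1,2-oxaaluminol-2-uide | CC1=CCO[Al-]1(OCCOC)OCCOC.[Na+] | intermediate
26 | (2Z)-3-iodobut-2-en-1-ol | C/C(I)=C/CO | intermediate
27 | tert-butyl{[(2Z)-3-iodobut-2-en-1-yl]oxy}dimethylsilane | C/C(I)=C/CO[Si](C)(C)C(C)(C)C | intermediate
28 | 9-{2-[(1R,2S,5R,9S)-bicyclic lactone of 23-9-yl]ethyl}-9-borabicyclo[3.3.1]nonane | C/C(=C/CC[C@@]12O[C@@H](CCB3C4CCCC3CCC4)[C@@](C)(CC[C@@H]1O[Si](C)(C)C(C)(C)C)OC2=O)CO[Si](C)(C)C(C)(C)C | intermediate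
29 | (1R,2S,5R,9S)-2-[(tert-butyldimethylsilyl)oxy]-9-{(3Z)-5-[(tert-butyldimethylsilyl)oxy]-3-methylpent-3-en-1-yl}-1-{(3Z)-5-[(tert-butyldimethylsilyl)oxy]-4-methylpent-3-en-1-yl}-5-methyl-6,8-dioxabicyclo[3.2.2]nonan-7-one | C/C(=C/CC[C@@]12O[C@@H](CC/C(C)=C\CO[Si](C)(C)C(C)(C)C)[C@@](C)(CC[C@@H]1O[Si](C)(C)C(C)(C)C)OC2=O)CO[Si](C)(C)C(C)(C)C | intermediate
30 | CNP0105745.1, (1R,2S,5R,9S)-2-hydroxy-9-[(3Z)-5-hydroxy-3-methylpent-3-en-1-yl]-1-[(3Z)-5-hydroxy-4-methylpent-3-en-1-yl]-5-methyl-6,8-dioxabicyclo[3.2.2]nonan-7-one | C/C(=C/CC[C@@]12O[C@@H](CC/C(C)=C\CO)[C@@](C)(CC[C@@H]1O)OC2=O)CO | target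

Total step count: 17. Longest linear sequence: 11 steps (steps 1–7, 12, 13, 16, 17, from nerol).

Steps most likely to fail

Step 13. Three processes may interfere:
- Face exchange of the allyl complex before ring closure would erode the C6 configuration.
- Closure of the seven-membered ring by a tertiary alkoxide may be slow.
- A silyl shift from O10 to O11 would free O10 for six-membered ring closure.

The fallback sets out from 20 and returns at 22. Pd(PPh3)4 with acetic acid in THF opens the vinyl epoxide in the 1,4 sense to the (E)-allylic acetate diol F1. Next, [Ir(cod)Cl]2 with a BINOL-derived phosphoramidite ligand acts on the zinc alkoxide made with Et2Zn and closes the oxepane at the branched allyl terminus. In this catalyst-controlled asymmetric allylic etherification the ligand, and no longer the epoxide, fixes 6S. Oxepane 22 is then lactonised to 23 as in the main route.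

Step 12. Facial selectivity at the ketone may be poor if magnesium bridges O10 despite the silyl group. Enolisation toward C10 or β-hydride reduction by the Grignard reagent may also compete. The fallback sets out from 10 and returns at 23.
- Ester exchange of 10 with (−)-8-phenylmenthol (Bu2SnO cat., toluene, 90 °C) gives the 8-phenylmenthyl α-keto ester F2. Its aryl ring covers one face of the magnesium-bridged s-cis dicarbonyl unit.
- By the known sense of this auxiliary the open face is the one that leads to 11R, so auxiliary control and Felkin–Anh control reinforce each other.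
- Addition of 19 should then give the 8-phenylmenthyl α-hydroxy ester F3.
- F3 is taken through the conditions of step 13, where the auxiliary alcohol leaves in place of ethanol.

Step 5. Facial selectivity may be modest with an unbranched aliphatic aldehyde, and self-aldolisation may compete. The fallback sets out from 6 and 7 and returns at 8.
- DBU-catalysed addition without stereocontrol gives the C10-epimeric diazo alcohols F4.
- IBX in DMSO oxidises them to the single α-diazo-β-keto ester F5.
- An enantioselective ketone reduction then sets 10S, using a ketoreductase with NADPH recycled by glucose dehydrogenase in pH 7 buffer. This reduction type is known for α-diazo-β-keto esters, and at this stage the two groups flanking the carbonyl differ strongly.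

Further compounds
F1 | step 13 | ethyl (2R,5Z)-2-{(1S,4R,5E)-7-acetoxy-1-[(tert-butyldimethylsilyl)oxy]-4-hydroxy-4-methylhept-5-en-1-yl}-7-[(tert-butyldimethylsilyl)oxy]-2-hydroxy-6-methylhept-5-enoate | CC(=O)OC/C=C/[C@](C)(O)CC[C@H](O[Si](C)(C)C(C)(C)C)[C@](O)(CC/C=C(/C)CO[Si](C)(C)C(C)(C)C)C(=O)OCC
F2 | step 12 | (1R,2S,5R)-5-methyl-2-(2-phenylpropan-2-yl)cyclohexyl (3S)-3-[(tert-butyldimethylsilyl)oxy]-5-[(2R,3S)-3-ethenyl-2-methyloxiran-2-yl]-2-oxopentanoate | C=C[C@@H]1O[C@]1(C)CC[C@H](O[Si](C)(C)C(C)(C)C)C(=O)C(=O)O[C@@H]1C[C@H](C)CC[C@H]1C(C)(C)c1ccccc1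
F3 | step 12 | (1R,2S,5R)-5-methyl-2-(2-phenylpropan-2-yl)cyclohexyl ester analogue of 20 (2R,5Z; side chain 1S; oxirane 2R,3S) | C=C[C@@H]1O[C@]1(C)CC[C@H](O[Si](C)(C)C(C)(C)C)[C@](O)(CC/C=C(/C)CO[Si](C)(C)C(C)(C)C)C(=O)O[C@@H]1C[C@H](C)CC[C@H]1C(C)(C)c1ccccc1
F4 | step 5 | ethyl 2-diazo-5-[(2R,3S)-3-ethenyl-2-methyloxiran-2-yl]-3-hydroxypentanoate (both C3 epimers) | C=C[C@@H]1O[C@]1(C)CCC(O)C(=[N+]=[N-])C(=O)OCC
F5 | step 5 | ethyl 2-diazo-5-[(2R,3S)-3-ethenyl-2-methyloxiran-2-yl]-3-oxopentanoate | C=C[C@@H]1O[C@]1(C)CCC(=O)C(=[N+]=[N-])C(=O)OCC
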